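## Retrosynthetic overview

1. The C40 polyene is cut at C11=C12 and C11'=C12' into three building blocks: a diol-end C15 phosphonium salt, 2,7-dimethylocta-2,4,6-trienedial (C10), and a furanoid-end C15 phosphonium salt, joined by two successive Wittig olefinations.
2. Both end groups come from one enantiopure oxirane, (1S,6R)-epoxy-β-cyclocitral, made by Katsuki–Sharpless epoxidation of β-cyclogeraniol (from 2-methylcyclohexanone).
3. Diol end: Wharton transposition and ozonolysis give an α-silyloxy ketone; Felkin-type acetylide addition sets C6; hydroalumination gives the 7E alkene.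
4. Furanoid end: alkyne homologation, Sonogashira coupling, syn-SN2' hydride opening to an α-hydroxyallene, then AgNO3-catalysed cyclisation (axis-to-centre transfer sets C8').
5. Ring order: both cyclohexane rings are carried from the starting ketone; the oxirane (step 6) is the first ring made and is reopened in both branches; the dihydrofuran ring closes in step 18, before any polyene coupling.

Assumption: carotenoid numbering (C1–C20, primed for the furanoid half) is used in the Why lines; conjugate bases made and consumed within one operation (enolates, acetylides, ylides) are not numbered separately; (2E)-3-methylpent-2-en-4-yn-1-ol is taken as a commercial single isomer.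

## Route

Step 1
Reactants: 1 2-methylcyclohexanone
Product: 2 2,6-dimethylcyclohexanone (cis/trans mixture)
Conditions: LiN(i-Pr)2, THF, −78 °C; MeI, −78 → 0 °C
Reagents that add atoms: iodomethane CI
Why: Kinetic enolate formation at the unsubstituted α-carbon and SN2 methylation (enolate alkylation); the α-stereocentres are erased in steps 2 and 3.

Step 2
Reactants: 2 2,6-dimethylcyclohexanone
Product: 3 2,2,6-trimethylcyclohexanone (racemic)
Conditions: LiN(i-Pr)2, THF, −78 → 0 °C; MeI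
Reagents that add atoms: iodomethane CI
Why: Either α-position gives the same tetrasubstituted enolate, whose C-methylation builds the gem-dimethyl carbon (enolate alkylation).

Step 3
Reactants: 3 2,2,6-trimethylcyclohexanone
Product: 4 2,6,6-trimethylcyclohex-1-en-1-yl trifluoromethanesulfonate
Conditions: LiN(i-Pr)2, THF, −78 → 0 °C; PhNTf2, 0 °C → rt
Reagents that add atoms: N-phenylbis(trifluoromethanesulfonimide) O=S(=O)(N(c1ccccc1)S(=O)(=O)C(F)(F)F)C(F)(F)F
Why: The only remaining α-hydrogen is removed and the enolate is O-sulfonylated (enol triflate formation), which also removes the racemic stereocentre.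

Step 4
Reactants: 4 2,6,6-trimethylcyclohex-1-en-1-yl trifluoromethanesulfonate
Product: 5 methyl 2,6,6-trimethylcyclohex-1-ene-1-carboxylate
Conditions: Pd(OAc)2 (5 mol%), 1,3-bis(diphenylphosphino)propane (5 mol%), CO (1 atm), MeOH, Et3N, DMF, 70 °C
Reagents that add atoms: carbon monoxide [C-]#[O+]; methanol CO
Why: Oxidative addition of zerovalent palladium to the vinyl triflate, CO insertion and methanolysis (Pd(OAc)2-catalysed alkoxycarbonylation) give the tetrasubstituted enoate.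

Step 5
Reactants: 5 methyl 2,6,6-trimethylcyclohex-1-ene-1-carboxylate
Product: 6 (2,6,6-trimethylcyclohex-1-en-1-yl)methanol
Conditions: i-Bu2AlH (2.5 equiv), CH2Cl2, −78 → 0 °C; aq. potassium sodium tartrate
Reagents that add atoms: none
Why: 1,2-Reduction of the hindered enoate by i-Bu2AlH gives the allylic alcohol without touching the tetrasubstituted alkene.

Step 6
Reactants: 6 (2,6,6-trimethylcyclohex-1-en-1-yl)methanol
Product: 7 [(1R,6R)-2,2,6-trimethyl-7-oxabicyclo[4.1.0]heptan-1-yl]methanol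
Conditions: Ti(O-i-Pr)4 (10 mol%), D-(−)-diethyl tartrate (12 mol%), t-BuOOH (2 equiv), 4 Å molecular sieves (Na12Al12Si12O48), CH2Cl2, −20 °C
Reagents that add atoms: tert-butyl hydroperoxide CC(C)(C)OO
Why: Katsuki–Sharpless asymmetric epoxidation: the complex of Ti(O-i-Pr)4 with (S,S)-diethyl tartrate delivers the peroxide oxygen to one enantioface of the allylic alcohol, setting both oxirane carbons as (1R,6R) (carotenoid C5 = R).

Step 7
Reactants: 7 [(1R,6R)-2,2,6-trimethyl-7-oxabicyclo[4.1.0]heptan-1-yl]methanol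
Product: 8 (1S,6R)-2,2,6-trimethyl-7-oxabicyclo[4.1.0]heptane-1-carbaldehyde
Conditions: (n-Pr4N)RuO4 (5 mol%), N-methylmorpholine N-oxide (1.5 equiv), 4 Å molecular sieves (Na12Al12Si12O48), CH2Cl2, rt
Reagents that add atoms: none
Why: Ley–Griffith oxidation stops at the non-enolisable aldehyde and leaves the oxirane intact (the C1 descriptor changes only through CIP priorities).

Step 8
Reactants: 8 (1S,6R)-2,2,6-trimethyl-7-oxabicyclo[4.1.0]heptane-1-carbaldehyde
Product: 10 (1R)-1,3,3-trimethyl-2-methylidenecyclohexan-1-ol, via epoxy hydrazone 9 (not isolated)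
Conditions: N2H4·H2O (3 equiv), AcOH (0.2 equiv), MeOH, 0 °C → rt
Reagents that add atoms: none
Why: Wharton transposition: the hydrazone opens the oxirane to a vinyldiazene that loses N2, giving the exocyclic alkene while the C5–O bond, and so the (R) carbinol centre, is never broken.

Step 9
Reactants: 10 (1R)-1,3,3-trimethyl-2-methylidenecyclohexan-1-ol
Product: 11 triethyl{[(1R)-1,3,3-trimethyl-2-methylidenecyclohexyl]oxy}silane
Conditions: Et3SiOTf, 2,6-lutidine, CH2Cl2, −78 → 0 °C
Reagents that add atoms: triethylsilyl trifluoromethanesulfonate CC[Si](CC)(CC)OS(=O)(=O)C(F)(F)F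
Why: Silylation of the tertiary alcohol with the silyl triflate (protection) installs the non-chelating α-silyloxy group needed in step 11.

Step 10
Reactants: 11 triethyl{[(1R)-1,3,3-trimethyl-2-methylidenecyclohexyl]oxy}silane
Product: 13 (2R)-2,6,6-trimethyl-2-[(triethylsilyl)oxy]cyclohexan-1-one, via spiro ozonide 12 (not isolated)
Conditions: O3, CH2Cl2, −78 °C; then PPh3, −78 °C → rt
Reagents that add atoms: ozone [O-][O+]=O
Why: Ozonolysis of the 1,1-disubstituted alkene and reductive cleavage of the ozonide give the α-silyloxy ketone with the quaternary stereocentre untouched.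

Step 11
Reactants: 13 (2R)-2,6,6-trimethyl-2-[(triethylsilyl)oxy]cyclohexan-1-one; 14 (2E)-3-methylpent-2-en-4-yn-1-ol
Product: 15 (1R,2R)-1-[(3E)-5-hydroxy-3-methylpent-3-en-1-yn-1-yl]-2,6,6-trimethyl-2-[(triethylsilyl)oxy]cyclohexan-1-ol
Conditions: 14, n-BuLi (2.1 equiv), THF, −78 → 0 °C; then 13, −78 → −20 °C; aq. NH4Cl at −20 °C
Reagents that add atoms: none
Why: 1,2-Addition of the acetylide (made with n-BuLi) to the non-enolisable ketone by axial attack anti to the axial, non-chelating C–OSiEt3 bond (polar Felkin–Anh model) puts the new hydroxyl cis to the silyloxy group, i.e. (1R,2R), the cis-5,6-diol pattern; the cold quench limits 1,2-silyl migration.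

Step 12
Reactants: 15 (1R,2R)-1-[(3E)-5-hydroxy-3-methylpent-3-en-1-yn-1-yl]-2,6,6-trimethyl-2-[(triethylsilyl)oxy]cyclohexan-1-ol
Product: 16 (2E,4E)-5-{(1S,2R)-1-hydroxy-2,6,6-trimethyl-2-[(triethylsilyl)oxy]cyclohexyl}-3-methylpenta-2,4-dien-1-ol
Conditions: NaAlH2(OCH2CH2OMe)2 (3.5 equiv), THF, 0 °C → rt; aq. potassium sodium tartrate
Reagents that add atoms: none
Why: Alkoxide-directed trans-hydroalumination of the propargylic alcohol by NaAlH2(OCH2CH2OMe)2 (hydride to C7, Al to C8) and protonolysis give the 7E alkene; the 9E bond and the silyl ether are unaffected.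

Step 13
Reactants: 16 (2E,4E)-5-{(1S,2R)-1-hydroxy-2,6,6-trimethyl-2-[(triethylsilyl)oxy]cyclohexyl}-3-methylpenta-2,4-dien-1-ol
Product: 18 [(2E,4E)-5-{(1S,2R)-1-hydroxy-2,6,6-trimethyl-2-[(triethylsilyl)oxy]cyclohexyl}-3-methylpenta-2,4-dien-1-yl](triphenyl)phosphonium bromide, via dienyl bromide 17 (not isolated)
Conditions: CBr4 (1.1 equiv), PPh3 (1.1 equiv), CH2Cl2, −20 °C; then PPh3 (1.5 equiv), rt
Reagents that add atoms: carbon tetrabromide BrC(Br)(Br)Br; triphenylphosphine c1ccc(cc1)P(c1ccccc1)c1ccccc1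
Why: Appel bromination touches only the primary allylic alcohol (the tertiary one is flanked by two quaternary carbons), and SN2 quaternisation by PPh3 gives the salt under non-acidic conditions that spare the tertiary allylic alcohol.

Step 14
Reactants: 19 methyl 3-oxobutanoate
Product: 20 methyl (2E)-3-{[(trifluoromethyl)sulfonyl]oxy}but-2-enoate
Conditions: Tf2O, aq. Me4NOH, hexanes, 5 °C → rt
Reagents that add atoms: trifluoromethanesulfonic anhydride O=S(=O)(OS(=O)(=O)C(F)(F)F)C(F)(F)F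
Why: O-Sulfonylation of the acetoacetate enolate; with the non-chelating tetramethylammonium counter-ion the enolate reacts in its extended form and gives the E enol triflate (OTf trans to CO2Me).

Step 15
Reactants: 8 (1S,6R)-2,2,6-trimethyl-7-oxabicyclo[4.1.0]heptane-1-carbaldehyde
Product: 21 (1R,6R)-1-ethynyl-2,2,6-trimethyl-7-oxabicyclo[4.1.0]heptane
Conditions: Me3SiCHN2, LiN(i-Pr)2, THF, −78 °C → rt
Reagents that add atoms: (trimethylsilyl)diazomethane C[Si](C)(C)C=[N+]=[N-]
Why: Colvin homologation: addition of Me3SiC(Li)N2, Peterson elimination, loss of N2 and 1,2-hydrogen shift of the alkylidene carbene turn the aldehyde into the terminal alkyne without touching the oxirane stereocentres.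

Step 16
Reactants: 21 (1R,6R)-1-ethynyl-2,2,6-trimethyl-7-oxabicyclo[4.1.0]heptane; 20 methyl (2E)-3-{[(trifluoromethyl)sulfonyl]oxy}but-2-enoate
Product: 22 methyl (2E)-3-methyl-5-[(1R,6R)-2,2,6-trimethyl-7-oxabicyclo[4.1.0]heptan-1-yl]pent-2-en-4-ynoate
Conditions: Pd(PPh3)4 (5 mol%), CuI (10 mol%), Et3N, THF, rt
Reagents that add atoms: none
Why: Sonogashira coupling with retention of the triflate geometry gives the 9E enynoate; oxidative addition to the activated C–OTf bond outruns ionisation of the fully substituted propargylic oxirane.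

Step 17
Reactants: 22 methyl (2E)-3-methyl-5-[(1R,6R)-2,2,6-trimethyl-7-oxabicyclo[4.1.0]heptan-1-yl]pent-2-en-4-ynoate
Product: 23 (2E)-5-[(2R)-2-hydroxy-2,6,6-trimethylcyclohexylidene]-3-methylpenta-2,4-dien-1-ol (allene axis R)
Conditions: i-Bu2AlH (5 equiv), CH2Cl2, −78 → 0 °C; aq. potassium sodium tartrate
Reagents that add atoms: none
Why: After 1,2-reduction of the ester, i-Bu2AlH bound to the oxirane oxygen delivers hydride to C8 on the face of the departing C6–O bond (syn SN2' reduction), fixing the (R)-allene axis and leaving the (R) C5 carbinol untouched.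

Step 18
Reactants: 23 (2E)-5-[(2R)-2-hydroxy-2,6,6-trimethylcyclohexylidene]-3-methylpenta-2,4-dien-1-ol (allene axis R)
Product: 24 (2E)-3-[(2S,7aR)-4,4,7a-trimethyl-2,4,5,6,7,7a-hexahydro-1-benzofuran-2-yl]but-2-en-1-ol
Conditions: AgNO3 (20 mol%), CaCO3, acetone/H2O (4:1), rt, dark
Reagents that add atoms: none
Why: AgNO3-catalysed 5-endo cycloisomerisation of the α-hydroxyallene: the hydroxyl adds to C8 in the plane of the activated C7=C8 bond, so the allene axis is translated into the (2S) centre (carotenoid 8'S) with the butenyl chain cis to the 7a-methyl.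

Step 19
Reactants: 24 (2E)-3-[(2S,7aR)-4,4,7a-trimethyl-2,4,5,6,7,7a-hexahydro-1-benzofuran-2-yl]but-2-en-1-ol
Product: 26 {(2E)-3-[(2S,7aR)-4,4,7a-trimethyl-2,4,5,6,7,7a-hexahydro-1-benzofuran-2-yl]but-2-en-1-yl}(triphenyl)phosphonium bromide, via allylic bromide 25 (not isolated)
Conditions: CBr4 (1.1 equiv), PPh3 (1.1 equiv), CH2Cl2, −30 °C; then PPh3 (1.5 equiv), rt
Reagents that add atoms: carbon tetrabromide BrC(Br)(Br)Br; triphenylphosphine c1ccc(cc1)P(c1ccccc1)c1ccccc1
Why: Appel bromination and SN2 quaternisation by PPh3 run without acid, so the doubly allylic C8'–O bond is not ionised and the 8'S centre is kept.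

Step 20
Reactants: 27 (2E)-1,4-dibromobut-2-ene
Product: 28 tetramethyl [(2E)-but-2-ene-1,4-diyl]bis(phosphonate)
Conditions: P(OMe)3 (4 equiv), neat, 110 °C, MeBr distilled off
Reagents that add atoms: trimethyl phosphite COP(OC)OC
Why: Double Michaelis–Arbuzov reaction of the allylic dibromide; the E double bond is not involved.

Step 21
Reactants: 28 tetramethyl [(2E)-but-2-ene-1,4-diyl]bis(phosphonate); 29 1,1-dimethoxypropan-2-one
Product: 31 (2E,4E,6E)-1,1,8,8-tetramethoxy-2,7-dimethylocta-2,4,6-triene, via monophosphonate acetal 30 (not isolated)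
Conditions: NaH (2.2 equiv), THF, 0 °C; then 29 (2.2 equiv in all), 0 °C → rt
Reagents that add atoms: 1,1-dimethoxypropan-2-one (second equivalent of 29) COC(OC)C(C)=O
Why: Twofold Horner–Wadsworth–Emmons olefination in which each phosphonate carbanion condenses with one molecule of the ketone (the first giving monophosphonate 30, the second equivalent completing the triene) forms mainly the E trisubstituted alkenes, with the acetal carbon trans to the chain.

Step 22
Reactants: 31 (2E,4E,6E)-1,1,8,8-tetramethoxy-2,7-dimethylocta-2,4,6-triene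
Product: 32 (2E,4E,6E)-2,7-dimethylocta-2,4,6-trienedial
Conditions: 1 M aq. HCl, THF, rt
Reagents that add atoms: water O
Why: Acetal hydrolysis releases the dialdehyde, and the acid equilibrates any Z enal to the crystalline all-E isomer.

Step 23
Reactants: 26 furanoid C15 phosphonium bromide; 32 (2E,4E,6E)-2,7-dimethylocta-2,4,6-trienedial (3 equiv)
Product: 33 (2E,4E,6E,8E,10E)-2,7-dimethyl-11-[(2S,7aR)-4,4,7a-trimethyl-2,4,5,6,7,7a-hexahydro-1-benzofuran-2-yl]dodeca-2,4,6,8,10-pentaenal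
Conditions: NaOMe (1.1 equiv) added slowly to 26 and 32, CH2Cl2/MeOH, 0 °C → rt, dark
Reagents that add atoms: none
Why: Wittig olefination of the semi-stabilised allylic ylide with one carbonyl of the symmetrical dialdehyde (used in excess) forms C11'=C12' mainly E (minor 11'Z isomer removed by chromatography); base-only conditions leave the acid-labile C8' centre alone.

Step 24
Reactants: 18 diol-end C15 phosphonium bromide; 33 furanoid C25 aldehyde
Product: 34 (5R,6S,5'R,8'S)-5',8'-epoxy-5-[(triethylsilyl)oxy]-5,6,5',8'-tetrahydro-β,β-caroten-6-ol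
Conditions: NaOMe (2.2 equiv), CH2Cl2/MeOH, rt, dark
Reagents that add atoms: none
Why: Wittig olefination joins the C15 ylide to the C25 aldehyde at C11=C12 (E favoured; the free tertiary hydroxyl tolerates methoxide), completing the C40 polyene with all stereocentres untouched.

Step 25
Reactants: 34 (5R,6S,5'R,8'S)-5',8'-epoxy-5-[(triethylsilyl)oxy]-5,6,5',8'-tetrahydro-β,β-caroten-6-ol
Product: 35 (5R,6S,5'R,8'S)-5',8'-epoxy-5,6,5',8'-tetrahydro-β,β-carotene-5,6-diol
Conditions: Bu4NF (3 equiv), THF, 0 °C → rt, dark, argon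
Reagents that add atoms: none
Why: Fluoride-mediated Si–O cleavage (desilylation) frees the C5 hydroxyl under non-acidic conditions that preserve the polyene and the epimerisable 8'S centre.

## Compound list

1 | 2-methylcyclohexanone (racemic) | CC1CCCCC1=O | starting material
2 | 2,6-dimethylcyclohexanone (cis/trans mixture) | CC1CCCC(C)C1=O | intermediate
3 | 2,2,6-trimethylcyclohexanone (racemic) | CC1CCCC(C)(C)C1=O | intermediate
4 | 2,6,6-trimethylcyclohex-1-en-1-yl trifluoromethanesulfonate | CC1=C(OS(=O)(=O)C(F)(F)F)C(C)(C)CCC1 | intermediate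
5 | methyl 2,6,6-trimethylcyclohex-1-ene-1-carboxylate | COC(=O)C1=C(C)CCCC1(C)C | intermediate
6 | (2,6,6-trimethylcyclohex-1-en-1-yl)methanol | OCC1=C(C)CCCC1(C)C | intermediate
7 | [(1R,6R)-2,2,6-trimethyl-7-oxabicyclo[4.1.0]heptan-1-yl]methanol | OC[C@@]12O[C@]1(C)CCCC2(C)C | intermediate
8 | (1S,6R)-2,2,6-trimethyl-7-oxabicyclo[4.1.0]heptane-1-carbaldehyde | O=C[C@@]12O[C@]1(C)CCCC2(C)C | intermediate
9 | epoxy hydrazone, (E)-{[(1R,6R)-2,2,6-trimethyl-7-oxabicyclo[4.1.0]heptan-1-yl]methylidene}hydrazine | N/N=C/[C@@]12O[C@]1(C)CCCC2(C)C | intermediate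
10 | (1R)-1,3,3-trimethyl-2-methylidenecyclohexan-1-ol | C=C1C(C)(C)CCC[C@@]1(C)O | intermediate
11 | triethyl{[(1R)-1,3,3-trimethyl-2-methylidenecyclohexyl]oxy}silane | C=C1C(C)(C)CCC[C@@]1(C)O[Si](CC)(CC)CC | intermediate
12 | spiro ozonide, triethyl{[(6R)-6,10,10-trimethyl-1,2,4-trioxaspiro[4.5]decan-6-yl]oxy}silane (both epimers at the spiro carbon) | C1OOC2(O1)C(C)(C)CCC[C@@]2(C)O[Si](CC)(CC)CC | intermediate
13 | (2R)-2,6,6-trimethyl-2-[(triethylsilyl)oxy]cyclohexan-1-one | O=C1C(C)(C)CCC[C@@]1(C)O[Si](CC)(CC)CC | intermediate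
14 | (2E)-3-methylpent-2-en-4-yn-1-ol | C#C/C(C)=C/CO | starting material
15 | (1R,2R)-1-[(3E)-5-hydroxy-3-methylpent-3-en-1-yn-1-yl]-2,6,6-trimethyl-2-[(triethylsilyl)oxy]cyclohexan-1-ol | OC/C=C(C)/C#C[C@]1(O)C(C)(C)CCC[C@@]1(C)O[Si](CC)(CC)CC | intermediate
16 | (2E,4E)-5-{(1S,2R)-1-hydroxy-2,6,6-trimethyl-2-[(triethylsilyl)oxy]cyclohexyl}-3-methylpenta-2,4-dien-1-ol | OC/C=C(C)/C=C/[C@]1(O)C(C)(C)CCC[C@@]1(C)O[Si](CC)(CC)CC | intermediate
17 | dienyl bromide, (1S,2R)-1-[(1E,3E)-5-bromo-3-methylpenta-1,3-dien-1-yl]-2,6,6-trimethyl-2-[(triethylsilyl)oxy]cyclohexan-1-ol | BrC/C=C(C)/C=C/[C@]1(O)C(C)(C)CCC[C@@]1(C)O[Si](CC)(CC)CC | intermediate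
18 | [(2E,4E)-5-{(1S,2R)-1-hydroxy-2,6,6-trimethyl-2-[(triethylsilyl)oxy]cyclohexyl}-3-methylpenta-2,4-dien-1-yl](triphenyl)phosphonium bromide | [Br-].c1ccccc1[P+](c1ccccc1)(c1ccccc1)C/C=C(C)/C=C/[C@]1(O)C(C)(C)CCC[C@@]1(C)O[Si](CC)(CC)CC | intermediate
19 | methyl 3-oxobutanoate | COC(=O)CC(C)=O | starting material
20 | methyl (2E)-3-{[(trifluoromethyl)sulfonyl]oxy}but-2-enoate | COC(=O)/C=C(C)/OS(=O)(=O)C(F)(F)F | intermediate
21 | (1R,6R)-1-ethynyl-2,2,6-trimethyl-7-oxabicyclo[4.1.0]heptane | C#C[C@@]12O[C@]1(C)CCCC2(C)C | intermediate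
22 | methyl (2E)-3-methyl-5-[(1R,6R)-2,2,6-trimethyl-7-oxabicyclo[4.1.0]heptan-1-yl]pent-2-en-4-ynoate | COC(=O)/C=C(C)/C#C[C@@]12O[C@]1(C)CCCC2(C)C | intermediate
23 | (2E)-5-[(2R)-2-hydroxy-2,6,6-trimethylcyclohexylidene]-3-methylpenta-2,4-dien-1-ol (allene axis R; C8–H on the face of the hydroxyl) | OC/C=C(C)/C([H])=[C@@]=C1C(C)(C)CCC[C@@]1(C)O | intermediate
24 | (2E)-3-[(2S,7aR)-4,4,7a-trimethyl-2,4,5,6,7,7a-hexahydro-1-benzofuran-2-yl]but-2-en-1-ol | OC/C=C(\C)[C@@H]1C=C2C(C)(C)CCC[C@@]2(C)O1 | intermediate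
25 | allylic bromide, (2S,7aR)-2-[(2E)-4-bromobut-2-en-2-yl]-4,4,7a-trimethyl-2,4,5,6,7,7a-hexahydro-1-benzofuran | BrC/C=C(\C)[C@@H]1C=C2C(C)(C)CCC[C@@]2(C)O1 | intermediate
26 | {(2E)-3-[(2S,7aR)-4,4,7a-trimethyl-2,4,5,6,7,7a-hexahydro-1-benzofuran-2-yl]but-2-en-1-yl}(triphenyl)phosphonium bromide | [Br-].c1ccccc1[P+](c1ccccc1)(c1ccccc1)C/C=C(\C)[C@@H]1C=C2C(C)(C)CCC[C@@]2(C)O1 | intermediate
27 | (2E)-1,4-dibromobut-2-ene | BrC/C=C/CBr | starting material
28 | tetramethyl [(2E)-but-2-ene-1,4-diyl]bis(phosphonate) | COP(=O)(OC)C/C=C/CP(=O)(OC)OC | intermediate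
29 | 1,1-dimethoxypropan-2-one | COC(OC)C(C)=O | starting material
30 | monophosphonate acetal, dimethyl [(2E,4E)-6,6-dimethoxy-5-methylhexa-2,4-dien-1-yl]phosphonate | COP(=O)(OC)C/C=C/C=C(\C)C(OC)OC | intermediate
31 | (2E,4E,6E)-1,1,8,8-tetramethoxy-2,7-dimethylocta-2,4,6-triene | COC(OC)/C(C)=C/C=C/C=C(\C)C(OC)OC | intermediate
32 | (2E,4E,6E)-2,7-dimethylocta-2,4,6-trienedial | O=C/C(C)=C/C=C/C=C(\C)C=O | intermediate
33 | (2E,4E,6E,8E,10E)-2,7-dimethyl-11-[(2S,7aR)-4,4,7a-trimethyl-2,4,5,6,7,7a-hexahydro-1-benzofuran-2-yl]dodeca-2,4,6,8,10-pentaenal | O=C/C(C)=C/C=C/C=C(C)/C=C/C=C(\C)[C@@H]1C=C2C(C)(C)CCC[C@@]2(C)O1 | intermediate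
34 | (5R,6S,5'R,8'S)-5',8'-epoxy-5-[(triethylsilyl)oxy]-5,6,5',8'-tetrahydro-β,β-caroten-6-ol (all-E) | CC(/C=C/C=C(C)/C=C/[C@]1(O)C(C)(C)CCC[C@@]1(C)O[Si](CC)(CC)CC)=C\C=C\C=C(C)\C=C\C=C(/C)[C@@H]1C=C2C(C)(C)CCC[C@@]2(C)O1 | intermediate
35 | (5R,6S,5'R,8'S)-5',8'-epoxy-5,6,5',8'-tetrahydro-β,β-carotene-5,6-diol (all-E) | CC(/C=C/C=C(C)/C=C/[C@]1(O)C(C)(C)CCC[C@@]1(C)O)=C\C=C\C=C(C)\C=C\C=C(/C)[C@@H]1C=C2C(C)(C)CCC[C@@]2(C)O1 | target

## Step count

Total step count: 25.
Longest linear sequence: 15 steps (steps 1–13, 24, 25; the path through steps 1–7, 15–19, 23–25 is also 15).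

## Steps most likely to fail, with fallbacks

Step 8 (Wharton transposition of a hindered, fully substituted epoxy aldehyde; azine formation or poor fragmentation). The fallback sets out from 7 and comes back at 10. The primary alcohol of 7 is converted with I2, PPh3 and imidazole (toluene, 60 °C) into (1S,6R)-1-(iodomethyl)-2,2,6-trimethyl-7-oxabicyclo[4.1.0]heptane F1. F1 is then heated with Zn dust in EtOH; Zn insertion into the C–I bond and β-elimination of the oxirane oxygen give 10, again without breaking the C–O bond at the carbinol centre.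

Step 11 (addition to a ketone flanked by two quaternary carbons, with facial selectivity resting on a conformational model). The fallback sets out from 10 and comes back at 16; C6 is set by a hydroxyl-directed reagent instead of by the ketone conformation. Hydrogen-bond-directed dihydroxylation of 10 with OsO4 and TMEDA (CH2Cl2, −78 °C, then aq. Na2SO3) puts both new hydroxyls syn to the existing one and gives (1R,2R)-1-(hydroxymethyl)-2,6,6-trimethylcyclohexane-1,2-diol F2. Et3SiOTf (2.1 equiv) with 2,6-lutidine silylates the primary and the more accessible tertiary hydroxyl to give (1R,2R)-2,6,6-trimethyl-2-[(triethylsilyl)oxy]-1-{[(triethylsilyl)oxy]methyl}cyclohexan-1-ol F3. Swern oxidation ((COCl)2, DMSO, Et3N) converts the primary silyl ether directly into (1S,2R)-1-hydroxy-2,6,6-trimethyl-2-[(triethylsilyl)oxy]cyclohexane-1-carbaldehyde F4. Me3SiCHN2 with LiN(i-Pr)2 homologates this to (1R,2R)-1-ethynyl-2,6,6-trimethyl-2-[(triethylsilyl)oxy]cyclohexan-1-ol F5. Sonogashira coupling with 20 (Pd(PPh3)4, CuI, Et3N) gives methyl (2E)-5-{(1R,2R)-1-hydroxy-2,6,6-trimethyl-2-[(triethylsilyl)oxy]cyclohexyl}-3-methylpent-2-en-4-ynoate F6. NaAlH2(OCH2CH2OMe)2 then reduces both the propargylic alkyne (to the 7E alkene) and the ester, giving 16.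

Step 17 (sense and fidelity of the SN2' hydride delivery, on which the C8' configuration depends). The fallback sets out from 8 and comes back at 24, avoiding the allene altogether. Aldol condensation of 8 with acetone (aq. NaOH) gives (3E)-4-[(1S,6R)-2,2,6-trimethyl-7-oxabicyclo[4.1.0]heptan-1-yl]but-3-en-2-one F7. Horner–Wadsworth–Emmons reaction with methyl (dimethoxyphosphoryl)acetate and NaH gives methyl (2E,4E)-3-methyl-5-[(1S,6R)-2,2,6-trimethyl-7-oxabicyclo[4.1.0]heptan-1-yl]penta-2,4-dienoate F8. i-Bu2AlH at −78 °C gives (2E,4E)-3-methyl-5-[(1S,6R)-2,2,6-trimethyl-7-oxabicyclo[4.1.0]heptan-1-yl]penta-2,4-dien-1-ol F9. A trace of pyridinium p-toluenesulfonate (CH2Cl2, 0 °C) then triggers the classical 5,6-epoxide to 5,8-furanoid rearrangement (oxirane opening to the dienyl cation, capture at C8 by the C5 oxygen). This gives 24 together with its C2 epimer (2E)-3-[(2R,7aR)-4,4,7a-trimethyl-2,4,5,6,7,7a-hexahydro-1-benzofuran-2-yl]but-2-en-1-ol F10, which is removed by chromatography.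

## Further compounds

F1 | step 8 | (1S,6R)-1-(iodomethyl)-2,2,6-trimethyl-7-oxabicyclo[4.1.0]heptane | IC[C@@]12O[C@]1(C)CCCC2(C)C
F2 | step 11 | (1R,2R)-1-(hydroxymethyl)-2,6,6-trimethylcyclohexane-1,2-diol | OC[C@]1(O)C(C)(C)CCC[C@@]1(C)O
F3 | step 11 | (1R,2R)-2,6,6-trimethyl-2-[(triethylsilyl)oxy]-1-{[(triethylsilyl)oxy]methyl}cyclohexan-1-ol | CC[Si](CC)(CC)OC[C@]1(O)C(C)(C)CCC[C@@]1(C)O[Si](CC)(CC)CC
F4 | step 11 | (1S,2R)-1-hydroxy-2,6,6-trimethyl-2-[(triethylsilyl)oxy]cyclohexane-1-carbaldehyde | O=C[C@]1(O)C(C)(C)CCC[C@@]1(C)O[Si](CC)(CC)CC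
F5 | step 11 | (1R,2R)-1-ethynyl-2,6,6-trimethyl-2-[(triethylsilyl)oxy]cyclohexan-1-ol | C#C[C@]1(O)C(C)(C)CCC[C@@]1(C)O[Si](CC)(CC)CC
F6 | step 11 | methyl (2E)-5-{(1R,2R)-1-hydroxy-2,6,6-trimethyl-2-[(triethylsilyl)oxy]cyclohexyl}-3-methylpent-2-en-4-ynoate | COC(=O)/C=C(C)/C#C[C@]1(O)C(C)(C)CCC[C@@]1(C)O[Si](CC)(CC)CC
F7 | step 17 | (3E)-4-[(1S,6R)-2,2,6-trimethyl-7-oxabicyclo[4.1.0]heptan-1-yl]but-3-en-2-one | CC(=O)/C=C/[C@@]12O[C@]1(C)CCCC2(C)C
F8 | step 17 | methyl (2E,4E)-3-methyl-5-[(1S,6R)-2,2,6-trimethyl-7-oxabicyclo[4.1.0]heptan-1-yl]penta-2,4-dienoate | COC(=O)/C=C(C)/C=C/[C@@]12O[C@]1(C)CCCC2(C)C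
F9 | step 17 | (2E,4E)-3-methyl-5-[(1S,6R)-2,2,6-trimethyl-7-oxabicyclo[4.1.0]heptan-1-yl]penta-2,4-dien-1-ol | OC/C=C(C)/C=C/[C@@]12O[C@]1(C)CCCC2(C)C
F10 | step 17 | (2E)-3-[(2R,7aR)-4,4,7a-trimethyl-2,4,5,6,7,7a-hexahydro-1-benzofuran-2-yl]but-2-en-1-ol | OC/C=C(\C)[C@H]1C=C2C(C)(C)CCC[C@@]2(C)O1
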